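The earlier runs and the new flask come from a simulation on assumed constants; scatter was added.

If I wanted to rank these set-ups from earlier closed-flask runs, I needed a number that carried from a flask to a tank, so I reckoned in rates.

| flask | starting material | second substrate | coupling partner | free catalyst | remark | time |
|---|---|---|---|---|---|---|
| ash | 0.010 M | 1 equiv | 2 equiv | 0.5 mol% | run made earlier |  |
| alder | 0.010 M | 1.4 equiv | 2 equiv | 0.5 mol% | run made earlier |  |
| maple | 0.010 M | 2.2 equiv | 2 equiv | 0.5 mol% | run made earlier |  |
| Wednesday's | 0.010 M | 1.00 equiv | 2.00 equiv | 0.5 mol% | a single well-mixed tank run continuously and read at steady state, 15 min in it on average |  |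
| Friday's | 0.010 M | 1.00 equiv | 2.00 equiv | 0.5 mol% | a closed flask charged with all of it at once and left for 15 min | 15 min |
| Saturday's | 0.010 M | 1.00 equiv | 2.00 equiv (fed, over 15.0 min) | 0.5 mol% | all but coupling partner at the start; coupling partner goes in evenly over 15.0 min, the run ends at 15 min | 15 min |
| Thursday's | 0.010 M | 1.00 equiv | 2.00 equiv | 0.5 mol% | one stirred flow tank at steady state, fed with the mixture as stated, mean residence time 75.0 min |  |

| run | time / min | target / % |
|---|---|---|
| ash | 0.667 | 2 |
| ash | 1.33 | 2 |
| ash | 2.00 | 4 |
| ash | 3.00 | 6 |
| ash | 5.00 | 8 |
| ash | 10.0 | 20 |
| alder | 1.33 | 2 |
| alder | 2.00 | 7 |
| alder | 3.00 | 5 |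
| alder | 5.00 | 7 |
| alder | 10.0 | 17 |
| alder | 15.0 | 27 |
| maple | 1.33 | 3 |
| maple | 2.00 | 3 |
| maple | 3.00 | 4 |
| maple | 5.00 | 10 |
| maple | 10.0 | 12 |
| maple | 15.0 | 23 |

(each reading ± 2 percentage points)

- the stated concentrations are those of everything mixed, before any reaction; amounts are the same in each set-up
- the numbers in the tables scatter with a standard deviation of 2 percentage points
- what may be going on: starting material + free catalyst <-> catalyst intermediate A; coupling partner + catalyst intermediate A -> free catalyst + target; coupling partner + catalyst intermediate B -> free catalyst + second product; second substrate + free catalyst <-> catalyst intermediate B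
- the feed brings no volume worth counting
- the earlier runs were made in a closed, stirred flask

- order of the set-ups by the amount of target at the outlet or at the end, in percent of the starting material put in, highest first (Wednesday's / Friday's / Saturday's / Thursday's)
- amount of target at the outlet or at the end, in percent of the starting material put in, Wednesday's
- amount of target at the outlet or at the end, in percent of the starting material put in, Friday's
- amount of target at the outlet or at the end, in percent of the starting material put in, Saturday's
- amount of target at the outlet or at the end, in percent of the starting material put in, Thursday's

The ash run has the recipe's charge and gave 20 % at 10.0 min, so I took 0.0200 /min of the charge as the starting rate, a mean over that time read from a reading with the scatter of 2 percentage points. The maple run, with more second substrate, read 12 % at that time, less than ash, but the recipe's level of second substrate is already inside the ash rate. I called the rate times the time the exposure, a pseudo-first-order quantity, and it came to 0.300 for Friday's. The earlier runs held coupling partner at one charge, so they gave no order in it, and I left its fall out.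

I then assumed that the rate falls in proportion to starting material. At the end of Friday's closed flask that put the rate at 0.741 of its start, so I reckoned 25.9 % for Friday's. A tank at steady state runs at outlet level, so on the same assumption its rate is cut by a factor of one plus the exposure: for Wednesday's, with the same exposure on average, I reckoned 23.1 %, less than for Friday's. Thursday's has an exposure of 1.50, for which I reckoned 60.0 %. Saturday's receives coupling partner evenly, so the amount fed averages half the charge. Assuming first order in coupling partner, which the runs did not show, I took an exposure of 0.150 for Saturday's, which gave 13.9 %.

The forecast gave 24 %, 27 %, 15 % and 52 % for Wednesday's, Friday's, Saturday's and Thursday's, lower than mine for Thursday's, “limited by partner shared with the second product”, with the order Thursday's > Friday's > Wednesday's > Saturday's, which was also mine. The flasks gave 24.0 %, 26.8 %, 19.1 % and 63.4 %, in the order Thursday's > Friday's > Wednesday's > Saturday's.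

    starting material + free catalyst ⇌ catalyst intermediate A (K = 1300 /M, k = 13.0 /M/s)
    coupling partner + catalyst intermediate A → free catalyst + target (k = 12.0 /M/s)
    coupling partner + catalyst intermediate B → free catalyst + second product (k = 7.00 /M/s)
    second substrate + free catalyst ⇌ catalyst intermediate B (K = 32.0 /M, k = 130 /M/s)

On the closed-flask reckoning, Saturday's result corresponds to an exposure of 0.211, more than my 0.150, and that is 0.705 of the full 0.300. At 9.14 min in Saturday's, catalyst intermediate B fell back 52 times faster than it went on. A neighbour of Saturday's with 2 mol% of free catalyst has 4.00 times the loading, so, taking exposure as proportional to loading, I get 0.846 and 57.1 % target. That flask gave 57.3 %.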